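If gas passes quickly into a stirred solution, the bench habit is to take the dissolved gas as standing at its saturation value and forget the transfer. We test that habit on a flask in which starting material takes up dissolved gas to give target, while target and starting material also combine to side product.

    gas phase ⇌ dissolved gas, rate k1*(csat - [dissolved gas]) (k1 = 3.6 s⁻¹, csat = 110 mM)
    starting material + dissolved gas → target (k2 = 4.2 L mol⁻¹ s⁻¹)
    target ⇌ isomer of the product (K3 = 0.37, k3 = 0.062 s⁻¹)
    starting material ⇌ dormant form (K4 = 2.2, k4 = 0.0072 s⁻¹)
    starting material + target → side product (k5 = 0.10 L mol⁻¹ s⁻¹)

starting material 1.5 M; gas phase 110 mM (held); time 1.0 min

- percentages count the starting material that a species holds: one side product counts as two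
- at the start none of the gas is dissolved
- run time (flask): 1.0 min

1. how much target there is at 1.0 min, in percent of the starting material charged
2. the change that raises the amount of target at 1.0 min, in percent of the starting material charged most ("none" if none brings more than 2 percentage points) (midnight / summer / none)
3. amount of target at 1.0 min, in percent of the starting material charged, after summer

- midnight: doubling the transfer coefficient of step 1, all else as stated
- summer: doubling the saturation concentration of gas phase, all else as stated

At first the habit looks sound. The transfer half-life, ln(2) over the transfer coefficient, is 0.193 s, shorter than the 1.50 s that starting material would have at 110 mM of dissolved gas. But step 2 uses dissolved gas with a half-life of 0.11 s at the charge, shorter than the transfer half-life by a factor of 1.75, so at the start the two rates are of like size. Both gas half-lives are shorter than 1.50 s, so we let gas coming in balance gas used: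

3.6 s⁻¹ × (c(sat) − c(dissolved gas)) = 4.2 L mol⁻¹ s⁻¹ × c(starting material) × c(dissolved gas)

c(dissolved gas) = c(sat) / (1 + c(starting material) / c(border))

The border charge c(border), the transfer coefficient divided by the rate constant of step 2, is 0.857 M: the amount of starting material at which dissolved gas stands at half of saturation. This flask is charged at 1.75 times the border, so by our line it opens at 36.4 % of saturation, or 0.0400 M.

Gas level matters because target's half-life by step 5 alone, with starting material as charged, is 0.077 min, shorter than the 1.0 min of reading. At the charge, summer gives 0.0800 M of dissolved gas and midnight 0.0587 M, less than summer. So we commit to summer; our reckoning stops at this ranking and gives no yield.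

The forecast says 51 % of target, summer as the best change and 61 % after it, holding that the “gas uptake is transfer-limited”.

The simulation gives 50.6 % of target, and summer as the best change, with a gain of 8.1 percentage points against 2.8 points for midnight, reaching 58.7 %.

In the flask at 0.100 min, starting material stood at 16.9 % of the charge and dissolved gas at 75.6 % of saturation, where our line, fed with that starting material, gives 77.2 %. The neighbour charged with 0.38 M lies below the border, at 0.443 of it, so the line opens it at 69.3 % of saturation. That neighbour ends with 66.3 % of target and 7.57 % of side product, against 28.6 % of side product in the flask.

The constants used here were drawn at random within sensible limits; the flask was simulated.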